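**Retrosynthetic overview**

- The target comes from a tricyclic alkene diol by double angeloylation, then a transposing allylic oxidation that makes the C11 ketone and the C9=C10 double bond.
- Seven-membered ring (formed last): the C6–C7 bond is made by adding a tertiary radical to the C=N of a cyclobutanone tosylhydrazone, which then loses N2 to leave C7–H. The C5 carbinol is set beforehand by an asymmetric Ni/Cr coupling.
- Cyclobutane (formed second, key step): the C2–C8 bond is made by a hydrogen-atom-transfer-initiated 4-exo radical closure onto the enone of a quinone monoketal adduct. The ketal carbon becomes C7.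
- Six-membered ring (first): o-cresol is dearomatised to the quinone monoketal, and its one stereocentre is set by Rh-catalysed asymmetric 1,4-addition of a hexadienyl boron reagent.
- Ring order: cyclohexenone, then bicyclo[3.1.1]heptane, then tricyclo[5.4.0.0(2,8)]undecane.

Assumption: the five numbered starting materials are bought as such (allylmagnesium bromide as its ether solution); the methyl-bearing CH next to the ring ketone of 10 is carried as the epimer drawn, and its configuration is irrelevant because that centre becomes sp2 in step 11.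

**Step 1**
Reactants: 1 o-cresol (2-methylphenol)
Product: 3 4,4-dimethoxy-2-methylcyclohexa-2,5-dien-1-one, via 4-methoxy-2-methylphenol 2 (not isolated)
Conditions: PhI(OAc)2 (2.2 equiv), MeOH, 0 °C to rt
Reagents that add atoms: methanol, CO
Why: Oxidative dearomatisation of a phenol by trivalent iodine, in which para-methoxylation followed by a second oxidation in methanol gives the quinone monoketal; no stereocentre is formed.

**Step 2**
Reactants: 4 2,3-dibromopropene; 5 allylmagnesium bromide
Product: 6 2-bromohexa-1,5-diene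
Conditions: Et2O, 0 °C to rt
Reagents that add atoms: none
Why: Grignard substitution of the allylic bromide (SN2 and SN2′ give the same product) leaves the vinylic bromide untouched; no stereocentre is formed.

**Step 3**
Reactants: 6 2-bromohexa-1,5-diene; 3 4,4-dimethoxy-2-methylcyclohexa-2,5-dien-1-one
Product: 9 (5S)-5-(hexa-1,5-dien-2-yl)-4,4-dimethoxy-2-methylcyclohex-2-en-1-one, via hexa-1,5-dien-2-yllithium 7 (not isolated), via lithium hexadienyl(trimethoxy)borate 8 (not isolated)
Conditions: t-BuLi (2 equiv), Et2O, −78 °C; B(OMe)3, −78 °C to rt; then 3 (0.7 equiv), [Rh(OH)((S)-BINAP)]2 (1.5 mol%), dioxane/H2O 10:1, 40 °C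
Reagents that add atoms: none
Why: Hayashi–Miyaura rhodium-catalysed asymmetric 1,4-addition of an alkenylboron reagent made in situ, which attacks only the unsubstituted enone (the α-methyl enone is inert), with (S)-BINAP delivering the alkenyl group to the same enone face that gives (S)-3-substituted cyclohexanones, here the (5S) centre that later fixes the absolute sense of the whole cage.

**Step 4**
Reactants: 9 (5S)-5-(hexa-1,5-dien-2-yl)-4,4-dimethoxy-2-methylcyclohex-2-en-1-one
Product: 10 (1R,2R,5S,6S)-6-(but-3-en-1-yl)-7,7-dimethoxy-2,6-dimethylbicyclo[3.1.1]heptan-3-one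
Conditions: Fe(acac)3 (30 mol%), PhSiH3 (2.5 equiv, slow addition), EtOH/(CH2OH)2 5:1, 60 °C, 0.01 M
Reagents that add atoms: none
Why: Proposed new method: iron-hydride hydrogen-atom transfer to the 1,1-disubstituted alkene (much faster than to the monosubstituted one) gives a tertiary radical on the axial C5 substituent that closes 4-exo-trig onto the enone β-carbon, helped by the gem-dimethoxy carbon inside the forming ring and made irreversible by fast reduction of the tertiary α-keto radical to the iron enolate and protonation, so that the cyclobutane bond (C2–C8 of the target) and the quaternary centre form with the larger butenyl chain exo and the new methyl endo over the ketone bridge; the closest known reaction types are the HAT-initiated reductive olefin–enone (Giese) coupling and 4-exo radical cyclisations onto unsaturated carbonyls promoted by gem-dialkoxy substitution or by titanocene.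

**Step 5**
Reactants: 10 (1R,2R,5S,6S)-6-(but-3-en-1-yl)-7,7-dimethoxy-2,6-dimethylbicyclo[3.1.1]heptan-3-one
Product: 12 3-[(1R,2R,5S,6S)-7,7-dimethoxy-2,6-dimethyl-3-oxobicyclo[3.1.1]heptan-6-yl]propanal, via ozonide 11 (not isolated)
Conditions: O3, CH2Cl2, −78 °C; Me2S, −78 °C to rt
Reagents that add atoms: ozone, [O-][O+]=O
Why: Ozonolysis with reductive work-up cleaves the only remaining alkene to the aldehyde; ketone, ketal and all stereocentres are untouched.

**Step 6**
Reactants: 12 3-[(1R,2R,5S,6S)-7,7-dimethoxy-2,6-dimethyl-3-oxobicyclo[3.1.1]heptan-6-yl]propanal; 13 2-bromoprop-2-en-1-ol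
Product: 14 (3R)-5-[(1R,2R,5S,6S)-7,7-dimethoxy-2,6-dimethyl-3-oxobicyclo[3.1.1]heptan-6-yl]-2-methylidenepentane-1,3-diol
Conditions: 13 (3 equiv), CrCl2 (6 equiv), NiCl2 (2 mol%), Si-face-selective chiral oxazoline–sulfonamide ligand (6.6 equiv, recovered), Et3N (6.6 equiv), THF, rt
Reagents that add atoms: none
Why: Nozaki–Hiyama–Kishi coupling (nickel-catalysed activation of the alkenyl bromide, addition of the alkenylchromium species) is selective for the aldehyde over ketone and ketal, and the chiral ligand on chromium directs addition to the Si face, setting the (3R) carbinol that becomes C5 of the target by reagent control.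

**Step 7**
Reactants: 14 (3R)-5-[(1R,2R,5S,6S)-7,7-dimethoxy-2,6-dimethyl-3-oxobicyclo[3.1.1]heptan-6-yl]-2-methylidenepentane-1,3-diol
Product: 15 3,7-bis(tosylhydrazone) of 6-[(3R)-3-hydroxy-4-(hydroxymethyl)pent-4-en-1-yl]-2,6-dimethylbicyclo[3.1.1]heptane-3,7-dione (ring stereocentres as in 14; C=N geometry not defined)
Conditions: TsNHNH2 (2.5 equiv), PPTS (20 mol%), MeOH, 50 °C
Reagents that add atoms: p-toluenesulfonyl hydrazide, Cc1ccc(cc1)S(=O)(=O)NN
Why: Acid-catalysed hydrazone formation, in which the ketone condenses directly and the dimethyl ketal exchanges through its oxocarbenium ion, converts both carbonyl carbons in one operation; no stereocentre of consequence is changed.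

**Step 8**
Reactants: 15 the bis(tosylhydrazone) above
Product: 16 7-tosylhydrazone of 6-[(3R)-3-hydroxy-4-(hydroxymethyl)pent-4-en-1-yl]-4,6-dimethylbicyclo[3.1.1]hept-2-en-7-one (ring stereocentres as in 14)
Conditions: LiN(i-Pr)2 (8 equiv), THF, −78 °C to rt; H2O
Reagents that add atoms: none
Why: Shapiro reaction, in which only the C3 hydrazone has an α-CH2 and gives the less substituted alkene after loss of sulfinate and N2, whereas the C7 hydrazone, flanked by two bridgeheads, is only N-deprotonated and recovered on quench; no stereocentre is changed.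

**Step 9**
Reactants: 16 the alkenyl mono(tosylhydrazone) above
Product: 18 6-(hydroxymethyl)-2,6,9-trimethyltricyclo[5.4.0.0(2,8)]undec-10-en-5-ol (C5–OH trans to the C6 hydroxymethyl; configured as in the target), via sulfonylhydrazine 17 (not isolated)
Conditions: Fe(acac)3 (30 mol%), PhSiH3 (3 equiv), EtOH, 60 °C, 0.005 M; then NaOAc, 80 °C
Reagents that add atoms: none
Why: Proposed new method: hydrogen-atom transfer to the 2-methylidene-1,3-diol alkene gives a tertiary radical that adds 7-exo to the hydrazone carbon from the only face the tether can reach (anti to the alkene bridge), the hydrazinyl radical is reduced and protonated to 17, and base-induced loss of sulfinate and N2 leaves C7–H, so that the C6–C7 bond and the C6 quaternary centre form with the larger hydroxymethyl group pseudo-equatorial and trans to the C5 oxygen; the closest known reaction types are the iron-catalysed HAT alkene–tosylhydrazone coupling, radical cyclisations onto N-aziridinyl imines and the reductive cleavage of alkyl sulfonylhydrazines to C–H.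

**Step 10**
Reactants: 18 the tricyclic diol above; 19 angelic acid ((2Z)-2-methylbut-2-enoic acid)
Product: 21 bis[(2Z)-2-methylbut-2-enoate] of 18 (diangelate), via mixed anhydride 20 (not isolated)
Conditions: 19 (5 equiv), 2,4,6-trichlorobenzoyl chloride (5 equiv), Et3N (10 equiv), toluene, rt; then 18, 80 °C
Reagents that add atoms: none
Why: Yamaguchi-type mixed-anhydride esterification run without a nucleophilic amine catalyst, so that the (Z)-2-methylbut-2-enoyl group is not isomerised to tiglate; no stereocentre is touched.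

**Step 11**
Reactants: 21 the diangelate above
Product: 22 [(1R,2R,5R,6S,7S,8R)-5-{[(2Z)-2-methylbut-2-enoyl]oxy}-2,6,9-trimethyl-11-oxotricyclo[5.4.0.0(2,8)]undec-9-en-6-yl]methyl (2Z)-2-methylbut-2-enoate (target)
Conditions: CrO3 (15 equiv), 3,5-dimethylpyrazole (15 equiv), CH2Cl2, −20 °C
Reagents that add atoms: chromium trioxide, O=[Cr](=O)=O
Why: Allylic oxidation with hexavalent chromium, in which the only abstractable allylic hydrogen (C9–H, the other being at a bridgehead) is removed and oxygen is placed on the far allyl terminus C11, giving the transposed, verbenone-type enone as in chromium oxidations of 3-alkylcycloalkenes to 3-alkylcycloalk-2-enones; the C9 stereocentre disappears and the electron-poor angelate alkenes are left alone.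

**Compound list**

1 | o-cresol (2-methylphenol) | Cc1ccccc1O | starting material
2 | 4-methoxy-2-methylphenol | COc1ccc(O)c(C)c1 | intermediate
3 | 4,4-dimethoxy-2-methylcyclohexa-2,5-dien-1-one | COC1(OC)C=CC(=O)C(C)=C1 | intermediate
4 | 2,3-dibromopropene | BrCC(Br)=C | starting material
5 | allylmagnesium bromide | C=CC[Mg]Br | starting material
6 | 2-bromohexa-1,5-diene | C=CCCC(Br)=C | intermediate
7 | hexa-1,5-dien-2-yllithium | [Li]C(=C)CCC=C | intermediate
8 | lithium (hexa-1,5-dien-2-yl)trimethoxyborate | [Li+].CO[B-](OC)(OC)C(=C)CCC=C | intermediate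
9 | (5S)-5-(hexa-1,5-dien-2-yl)-4,4-dimethoxy-2-methylcyclohex-2-en-1-one | COC1(OC)[C@@H](CC(=O)C(C)=C1)C(=C)CCC=C | intermediate
10 | (1R,2R,5S,6S)-6-(but-3-en-1-yl)-7,7-dimethoxy-2,6-dimethylbicyclo[3.1.1]heptan-3-one (6-methyl over the ketone bridge, chain anti) | COC1(OC)[C@H]2CC(=O)[C@H](C)[C@@H]1[C@@]2(C)CCC=C | intermediate
11 | ozonide (1,2,4-trioxolane) of 10, both epimers at the trioxolane carbon | COC1(OC)[C@H]2CC(=O)[C@H](C)[C@@H]1[C@@]2(C)CCC3OCOO3 | intermediate
12 | 3-[(1R,2R,5S,6S)-7,7-dimethoxy-2,6-dimethyl-3-oxobicyclo[3.1.1]heptan-6-yl]propanal | COC1(OC)[C@H]2CC(=O)[C@H](C)[C@@H]1[C@@]2(C)CCC=O | intermediate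
13 | 2-bromoprop-2-en-1-ol | OCC(Br)=C | starting material
14 | (3R)-5-[(1R,2R,5S,6S)-7,7-dimethoxy-2,6-dimethyl-3-oxobicyclo[3.1.1]heptan-6-yl]-2-methylidenepentane-1,3-diol | COC1(OC)[C@H]2CC(=O)[C@H](C)[C@@H]1[C@@]2(C)CC[C@@H](O)C(=C)CO | intermediate
15 | 3,7-bis(tosylhydrazone) of 6-[(3R)-3-hydroxy-4-(hydroxymethyl)pent-4-en-1-yl]-2,6-dimethylbicyclo[3.1.1]heptane-3,7-dione, ring stereocentres as in 14 | Cc1ccc(cc1)S(=O)(=O)NN=C1[C@H]2CC(=NNS(=O)(=O)c3ccc(C)cc3)[C@H](C)[C@@H]1[C@@]2(C)CC[C@@H](O)C(=C)CO | intermediate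
16 | 7-tosylhydrazone of 6-[(3R)-3-hydroxy-4-(hydroxymethyl)pent-4-en-1-yl]-4,6-dimethylbicyclo[3.1.1]hept-2-en-7-one, ring stereocentres as in 14 | Cc1ccc(cc1)S(=O)(=O)NN=C1[C@H]2C=C[C@H](C)[C@@H]1[C@@]2(C)CC[C@@H](O)C(=C)CO | intermediate
17 | N'-[5-hydroxy-6-(hydroxymethyl)-2,6,9-trimethyltricyclo[5.4.0.0(2,8)]undec-10-en-7-yl]-4-methylbenzenesulfonohydrazide, stereocentres as in 18 | OC[C@]1(C)[C@]2(NNS(=O)(=O)c4ccc(C)cc4)[C@H]3C=C[C@H](C)[C@@H]2[C@@]3(C)CC[C@H]1O | intermediate
18 | 6-(hydroxymethyl)-2,6,9-trimethyltricyclo[5.4.0.0(2,8)]undec-10-en-5-ol, C5–OH trans to C6–CH2OH, skeleton as in the target | OC[C@]1(C)[C@@H]2[C@H]3C=C[C@H](C)[C@@H]2[C@@]3(C)CC[C@H]1O | intermediate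
19 | angelic acid, (2Z)-2-methylbut-2-enoic acid | C/C=C(/C)C(=O)O | starting material
20 | (2Z)-2-methylbut-2-enoic 2,4,6-trichlorobenzoic anhydride | C/C=C(/C)C(=O)OC(=O)c1c(Cl)cc(Cl)cc1Cl | intermediate
21 | diangelate of 18 | C/C=C(/C)C(=O)OC[C@]1(C)[C@@H]2[C@H]3C=C[C@H](C)[C@@H]2[C@@]3(C)CC[C@H]1OC(=O)/C(C)=C\C | intermediate
22 | [(1R,2R,5R,6S,7S,8R)-5-{[(2Z)-2-methylbut-2-enoyl]oxy}-2,6,9-trimethyl-11-oxotricyclo[5.4.0.0(2,8)]undec-9-en-6-yl]methyl (2Z)-2-methylbut-2-enoate | C/C=C(/C)C(=O)OC[C@]1(C)[C@@H]2[C@H]3C(=O)C=C(C)[C@@H]2[C@@]3(C)CC[C@H]1OC(=O)/C(C)=C\C | target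

**Step count and risks**

Total steps: 11. Longest linear sequence: 10 steps (steps 2 to 11; equally step 1, then 3 to 11).

The three steps most likely to fail are 4, 9 and 10.

Step 4 (4-exo closure). If the tertiary radical is reduced or isomerised by the iron hydride faster than it closes, the fallback sets out from 9 and makes the same radical without a hydride donor. Mukaiyama hydration (Co(acac)2, PhSiH3, O2, i-PrOH) of the 1,1-disubstituted alkene gives the tertiary alcohol F1. Methyl chlorooxoacetate with Et3N and DMAP gives the methyl oxalate F2, and aqueous CsOH gives the cesium oxalate F3. Visible-light photoredox decarboxylation (Ir[dF(CF3)ppy]2(dtbbpy)PF6, blue light, aqueous DME) releases the radical, which closes onto the enone and is reduced to the enolate. The route is rejoined at 10.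

Step 9 (radical addition to the hindered C=N, and the C6 configuration). The fallback sets out from 16 and uses the ketone as acceptor, then deletes the extra hydroxyl. Acetone with BF3·OEt2 exchanges the hydrazone off and ties the diol up in one operation, giving the cyclobutanone acetonide F4. The HAT ketone–olefin cyclisation (Fe(acac)3, PhSiH3, EtOH) gives the tricyclic tertiary cyclobutanol F5. Methyl chlorooxoacetate with DMAP gives the methyl oxalate F6, and Bu3SnH with AIBN in toluene at 110 °C deoxygenates through the cyclobutyl radical to the acetonide F7. Aqueous acetic acid then returns to the route at 18.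

Step 10 (acylating the neopentyl secondary alcohol without angelate-to-tiglate isomerisation). The fallback sets out from 18 and builds the Z double bonds after acylation. 2-Bromopropanoyl bromide and pyridine give the bis(2-bromopropanoate) F8. An Arbuzov reaction with tris(2,2,2-trifluoroethyl) phosphite at 140 °C gives the bis-phosphonate F9. Z-selective Still–Gennari olefination with acetaldehyde (KN(SiMe3)2, 18-crown-6, THF, −78 °C) returns to the route at 21.

**Further compounds**

F1 | step 4 | (5S)-5-(2-hydroxyhex-5-en-2-yl)-4,4-dimethoxy-2-methylcyclohex-2-en-1-one, both carbinol epimers | COC1(OC)[C@@H](CC(=O)C(C)=C1)C(C)(O)CCC=C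
F2 | step 4 | methyl oxalate of F1 | COC1(OC)[C@@H](CC(=O)C(C)=C1)C(C)(OC(=O)C(=O)OC)CCC=C
F3 | step 4 | cesium oxalate of F1 | [Cs+].COC1(OC)[C@@H](CC(=O)C(C)=C1)C(C)(OC(=O)C([O-])=O)CCC=C
F4 | step 9 | 6-{2-[(4R)-2,2-dimethyl-5-methylidene-1,3-dioxan-4-yl]ethyl}-4,6-dimethylbicyclo[3.1.1]hept-2-en-7-one, ring stereocentres as in 16 | O=C1[C@H]2C=C[C@H](C)[C@@H]1[C@@]2(C)CC[C@H]3OC(C)(C)OCC3=C
F5 | step 9 | acetonide of the 7-hydroxy analogue of 18 (tertiary cyclobutanol) | CC1(C)OC[C@]2(C)[C@]3(O)[C@H]4C=C[C@H](C)[C@@H]3[C@@]4(C)CC[C@H]2O1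
F6 | step 9 | methyl oxalate of F5 | CC1(C)OC[C@]2(C)[C@]3(OC(=O)C(=O)OC)[C@H]4C=C[C@H](C)[C@@H]3[C@@]4(C)CC[C@H]2O1
F7 | step 9 | acetonide of 18 | CC1(C)OC[C@]2(C)[C@@H]3[C@H]4C=C[C@H](C)[C@@H]3[C@@]4(C)CC[C@H]2O1
F8 | step 10 | bis(2-bromopropanoate) of 18, both epimers at each bromo carbon | CC(Br)C(=O)OC[C@]1(C)[C@@H]2[C@H]3C=C[C@H](C)[C@@H]2[C@@]3(C)CC[C@H]1OC(=O)C(C)Br
F9 | step 10 | bis{2-[bis(2,2,2-trifluoroethoxy)phosphoryl]propanoate} of 18 | CC(P(=O)(OCC(F)(F)F)OCC(F)(F)F)C(=O)OC[C@]1(C)[C@@H]2[C@H]3C=C[C@H](C)[C@@H]2[C@@]3(C)CC[C@H]1OC(=O)C(C)P(=O)(OCC(F)(F)F)OCC(F)(F)F
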